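The runs come from a simulation with made-up constants; scatter was added.

From the early days of the earlier runs onward I followed one free monomer and asked its chance per day of being taken into a chain, while the initiator, charged at a few mol%, kept starting chains.

| flask | free monomer | initiator | remark | time |
|---|---|---|---|---|
| noon | 0.50 M | 2.7 mol% | run made earlier |  |
| summer | 0.50 M | 6.1 mol% | run made earlier |  |
| dawn | 0.25 M | 4.1 mol% | run made earlier |  |
| red | 0.50 M | 4.1 mol% |  | 10 d |
| amber | 0.50 M | 4.1 mol% |  | 5.0 d |

| run | time / d | monomer in chains / % | free monomer / % |
|---|---|---|---|
| noon | 1.04 | 18.5 | 80.8 |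
| noon | 3.00 | 43.8 | 55.2 |
| noon | 6.00 | 69.3 | 30.0 |
| noon | 8.00 | 78.5 | 21.2 |
| noon | 12.0 | 90.2 | 9.6 |
| summer | 1.04 | 26.7 | 73.2 |
| summer | 3.00 | 58.2 | 41.7 |
| summer | 6.00 | 82.6 | 16.7 |
| summer | 8.00 | 90.0 | 8.8 |
| summer | 12.0 | 96.0 | 2.9 |
| dawn | 2.50 | 35.7 | 64.6 |
| dawn | 5.00 | 57.1 | 41.6 |
| dawn | 8.00 | 74.5 | 25.8 |
| dawn | 10.0 | 81.1 | 17.6 |
| dawn | 12.0 | 85.0 | 12.5 |

(standard deviation of a reading: 0.5 percentage points)

- the average divides the monomer in chains by the number of chains, living and dead together; two radicals that join make one chain
- what was read earlier has a scatter of 0.5 percentage points, one standard deviation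
- the earlier runs do not show the number of chains; that part of a forecast is a guess

- which of the two ends with the longer chains by the average number of monomer units in a chain (living and dead chains, two that joined counted as one) ("neither" if they lie within 10 %) (red / amber / neither)
- average number of monomer units in a chain (living and dead chains, two that joined counted as one) at the end, red
- average number of monomer units in a chain (living and dead chains, two that joined counted as one) at the end, amber

The noon run left 9.6 % free monomer at 12.0 d, which read as a chance of 0.195 d⁻¹ (a pseudo-first-order constant), and the summer run read 0.295 d⁻¹, a ratio of 1.51 against 1.50 for the square root of the loadings. I doubted that a root of loading alone would carry over to another concentration, but the root of initiator concentration predicted 0.170 d⁻¹ for the dawn run, which read 0.173 d⁻¹. Red and amber therefore got 0.241 d⁻¹, so I expected 91.0 % conversion in red and 70.0 % in amber.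

Assuming that chains are started steadily in proportion to initiator, I reckoned with a length index, the conversion of free monomer divided by initiator loading and time, which is 3.41 d⁻¹ for amber and 2.22 d⁻¹ for red. My objection was that initiator might fade, and the noon chance read over the first 1.04 d was indeed 0.205 d⁻¹, higher than the 0.195 d⁻¹ read over the whole run. Through the root, that loose reading meant roughly 9.25 % less initiator, so I kept the index. It gave amber longer than red by a factor 1.54, but the index by itself gave no absolute length.

The forecast said amber, with 1200 units for red (range 300 to 6000) and 1900 for amber (range 450 to 9000), adding: “The absolute length is a guess.”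

    free monomer + initiating radical → growing radical + monomer in chains (k = 20000 M⁻¹ s⁻¹)
    2 growing radical → dead chain (k = 1.70 × 10⁸ M⁻¹ s⁻¹)
    free monomer + growing radical → monomer in chains + growing radical, rate k3*[growing radical]*[free monomer] (k = 31000 M⁻¹ min⁻¹)
    initiator → 2 initiating radical (k = 1.50 × 10⁻⁵ min⁻¹)
    free monomer → decomposition product (k = 1.50 × 10⁻⁶ min⁻¹)

The flask gave 113 units in red and 166 in amber, so amber was longer by a factor 1.47, against the index's 1.54, while the forecast's amber length stood at 11.4 times the flask's. In amber, free monomer went 91 times as fast into growth as into starting chains at 1.75 d, and 43 times as fast at 5.00 d. Initiator's half-life stood at 32 d at 1.75 d, with 90 % of amber's charge left at 5.00 d. For the neighbour of amber with 1 mol% initiator, the root gives 44.8 % conversion, and amber's length scaled by the index gives 437, where that flask stood at 434.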